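**The decision.** I choose to reckon what each flask turns per hour in molar terms, rather than what fraction of its electrophile it turns, and I test that choice on the autumn and winter runs.

| flask | electrophile | free base | scavenger | gas | remark | time |
|---|---|---|---|---|---|---|
| autumn | 0.30 M | 1.3 equiv (fed, over 12 h) | 0.50 equiv | 13 mM (held) | run made earlier; the fed solution adds 0.20 times the starting volume |  |
| winter | 0.30 M | 6.1 equiv (fed, over 12 h) | 0.50 equiv | 13 mM (held) | run made earlier; the fed solution adds 0.20 times the starting volume |  |
| red | 0.30 M | 4.80 equiv (fed, over 12 h) | 0.500 equiv | 13 mM (held) | the fed solution adds 0.20 times the starting volume | 12 h |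
| violet | 0.30 M | 1.20 equiv (fed, over 12 h) | 0.500 equiv | 13 mM (held) | the fed solution adds 0.20 times the starting volume | 12 h |
| grey | 0.30 M | 2.40 equiv (fed, over 12 h) | 0.500 equiv | 13 mM (held) | the fed solution adds 0.20 times the starting volume | 12 h |

| run | time / h | electrophile / % | product / % |
|---|---|---|---|
| autumn | 0.333 | 98 | 0 |
| autumn | 1.00 | 91 | 7 |
| autumn | 1.50 | 94 | 12 |
| autumn | 2.50 | 85 | 12 |
| autumn | 4.00 | 79 | 23 |
| autumn | 5.00 | 73 | 28 |
| autumn | 6.00 | 67 | 35 |
| winter | 0.500 | 98 | 3 |
| winter | 0.667 | 97 | 6 |
| winter | 1.00 | 96 | 3 |
| winter | 1.50 | 89 | 8 |
| winter | 2.50 | 86 | 17 |
| winter | 4.00 | 72 | 26 |
| winter | 6.00 | 59 | 39 |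

(scatter of a reading: 2 percentage points)

* part of the electrophile that has reacted at the end, red
* part of the electrophile that has reacted at the end, violet
* part of the electrophile that has reacted at the end, grey
* what raising the equivalents of free base from its lowest to its highest value here does to the part of the electrophile that has reacted (changes below 5 percentage points count as none) (it rises / it falls / no change)

- what is said of acid set free includes idle adduct
- amounts are per litre of the starting volume; all of the dose is in the solution fed
- at the start none of nucleophile is dissolved
- steps thought possible: electrophile + nucleophile -> acid set free + product; nucleophile + acid set free <-> protonated nucleophile; acid set free + free base <-> salt of the base; acid set free + free base <-> idle adduct; acid set free + scavenger -> scavenged by-product; gas <-> nucleophile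

**First instants.** No nucleophile is dissolved at the start, and the gas is held at 13 mM, far less than the 0.30 M of electrophile, so the electrophile waits for nucleophile to cross over, and whatever arrives meets plenty of partner. I therefore expect a steady output per hour, zero order in electrophile, and not a decay.

**The middle.** In winter, product comes at 0.0204 M/h up to 2.50 h and at 0.0189 M/h from there to 6.00 h, which shows no slowing beyond the scatter. Averaging electrophile lost and product made at the last winter reading gives 0.0200 M/h, and this is my pace v, the electrophile turned per hour per litre of starting volume. The same reading in autumn gives 0.0170 M/h, so going from 1.3 equiv to 6.1 equiv of free base lifts the pace by 0.00300 M/h.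

**The end.** Dividing the charge by the winter pace gives a clearing time of 15.0 h, longer than the 12 h run, so even at that pace electrophile remains at the end. Placing grey and red between the two paces on the logarithm of their free base, and extending that line below the autumn run for violet, whose 1.20 equiv lies under the 1.3 equiv of autumn, I reckon 67.4% for violet, 72.8% for grey and 78.1% for red, a rise beyond 5 percentage points.

**The forecast.** The forecast gives 56% for violet, 60% for grey and 64% for red, with the answer it rises, on the ground that “The electrophile falls at a near first-order rate”. We agree on the direction, but its curve bends where my line does not, so my numbers stand higher.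

**The result.** The flask gives 68.1% for violet, 72.7% for grey and 77.9% for red, and the answer is it rises, by 9.8 points.

    electrophile + nucleophile → acid set free + product (k = 1.90 /M/min)
    nucleophile + acid set free ⇌ protonated nucleophile, settled at all times (K = 1.30 × 10⁵ /M)
    acid set free + free base ⇌ salt of the base (K = 2.00 × 10⁵ /M, k = 0.0580 /M/min)
    acid set free + free base ⇌ idle adduct, settled at all times (K = 300 /M)
    acid set free + scavenger → scavenged by-product (k = 0.100 /M/min)
    gas ⇌ nucleophile, rate k6*(csat - [nucleophile]) (kL = 0.0360 /min)

**Straight line.** Red ran at 0.0195 M/h against the pace 0.0200 M/h, with 18% of its product-making turnover done by 2.40 h, and the gap between red and violet comes mainly from the difference in equivalents of free base, since red stands at 77.9% with that difference and at 68.1% without it. The neighbour of red charged with 0.18 M has a clearing time of 9.00 h at that pace, shorter than its run, and it reaches 94.7%, with 5.3% of its electrophile still there.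

Readings and results stem from a simulated flask with constants of no real substance, noise included.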